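**Retrosynthetic overview**

1. Target 21 ← desilylation of 20 ← ether closure (O1–CH2, monotosylate displacement) of 1,4-diol 17 ← LiBH4 opening of lactone 16; the S carbinol ← chelate-controlled reduction of the aroyl ketone of 14.
2. Key disconnection C3–C4: trans-keto lactone 14 ← divalent-rhodium carbenoid 1,5 C–H insertion of diazo keto ester 13.
3. Feature used: in the tetrahydrofuran (O1, C2, C3, C4, C5), C3 lies between the carbinol carbon and C2, both of which can be carbonyl carbons flanking a carbene carbon, while C4 is the middle CH2 of an ArCH2–CH2–CH2–O chain (benzyl carbon, C4, C5, O1).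
4. 13 ← diazo transfer on keto ester 12 ← alcohol 5 (from sinapic acid) + acyl Meldrum's acid 10 (from syringic acid).
5. Ring order: the only new ring is formed as the gamma-lactone in step 8, opened in step 11 and closed again as the tetrahydrofuran in step 12.

Key step: step 8

Assumption: one enantiomer of Rh2(PTTL)4 is taken to give the 4R lactone; the sense of induction cannot be assigned with certainty beforehand, so that enantiomer is identified by a test reaction.

Abbreviations: TBS = tert-butyldimethylsilyl; Ar = 4-(tert-butyldimethylsilyloxy)-3,5-dimethoxyphenyl.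

**Route**

Step 1
Reactants: 1 sinapic acid
Product: 2 3-(4-hydroxy-3,5-dimethoxyphenyl)propanoic acid
Conditions: H2 (1 atm), 10% Pd/C, MeOH, rt
Reagents that add atoms: none
Why: Heterogeneous catalytic hydrogenation should saturate only the cinnamic C=C at 1 atm and room temperature, the arene, acid and phenol being inert.

Step 2
Reactants: 2 3-(4-hydroxy-3,5-dimethoxyphenyl)propanoic acid
Product: 4 3-Ar-propanoic acid, via silyl ester 3 (not isolated)
Conditions: TBSCl (2.5 equiv), imidazole, DMF, rt; then AcOH/THF/H2O (3:1:1), rt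
Reagents that add atoms: tert-butyldimethylsilyl chloride (TBSCl), CC(C)(C)[Si](C)(C)Cl
Why: Imidazole-promoted silylation should cap both the hindered phenol and the acid, and the silyl ester, far more labile than the aryl silyl ether, should then be hydrolysed selectively by dilute aqueous acetic acid.

Step 3
Reactants: 4 3-Ar-propanoic acid
Product: 5 3-Ar-propan-1-ol
Conditions: BH3·SMe2, THF, 0 °C → rt; MeOH quench
Reagents that add atoms: none
Why: Borane reduction of a carboxylic acid to the primary alcohol is chemoselective and should leave the aryl silyl ether and the methyl ethers untouched.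

Step 4
Reactants: 6 syringic acid
Product: 8 4-(tert-butyldimethylsilyloxy)-3,5-dimethoxybenzoic acid, via silyl ester 7 (not isolated)
Conditions: TBSCl (2.5 equiv), imidazole, DMF, rt; then AcOH/THF/H2O (3:1:1), rt
Reagents that add atoms: tert-butyldimethylsilyl chloride (TBSCl), CC(C)(C)[Si](C)(C)Cl
Why: Same silylation and selective silyl ester hydrolysis as in step 2, leaving only the phenol protected.

Step 5
Reactants: 8 4-(tert-butyldimethylsilyloxy)-3,5-dimethoxybenzoic acid; 9 Meldrum's acid
Product: 10 5-[Ar(hydroxy)methylidene]-2,2-dimethyl-1,3-dioxane-4,6-dione (enolised acyl Meldrum's acid)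
Conditions: DCC, DMAP, CH2Cl2, 0 °C → rt; cold aq KHSO4 wash, used crude
Reagents that add atoms: none
Why: Carbodiimide activation with DMAP acyl transfer (Steglich-type C-acylation, first half of the Oikawa–Yonemitsu keto ester synthesis) should acylate the acidic methylene of Meldrum's acid.

Step 6
Reactants: 10 acyl Meldrum's acid; 5 3-Ar-propan-1-ol
Product: 12 3-Ar-propyl 3-Ar-3-oxopropanoate, via aroylketene 11 (not isolated)
Conditions: toluene, 90 °C
Reagents that add atoms: none
Why: On heating, the acyl Meldrum's acid should lose acetone and CO2 to an aroylketene that the primary alcohol traps as the beta-keto ester (Oikawa–Yonemitsu alcoholysis), under neutral conditions that the aryl silyl ethers tolerate.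

Step 7
Reactants: 12 3-Ar-propyl 3-Ar-3-oxopropanoate
Product: 13 3-Ar-propyl 2-diazo-3-Ar-3-oxopropanoate
Conditions: p-ABSA, Et3N, MeCN, 0 °C → rt
Reagents that add atoms: 4-acetamidobenzenesulfonyl azide (p-ABSA), CC(=O)Nc1ccc(cc1)S(=O)(=O)N=[N+]=[N-]
Why: Regitz diazo transfer to the doubly activated methylene should proceed with triethylamine alone, a base too weak to disturb the aryl silyl ethers.

Step 8
Reactants: 13 3-Ar-propyl 2-diazo-3-Ar-3-oxopropanoate
Product: 14 (3S,4R)-3-(Ar-carbonyl)-4-(Ar-methyl)dihydrofuran-2(3H)-one (trans)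
Conditions: Rh2(PTTL)4 (2 mol%) of the handedness that delivers the 4R lactone, CH2Cl2, 4 Å MS, 0 °C → rt, slow addition of 13
Reagents that add atoms: none
Why: Rh2(PTTL)4, dirhodium tetrakis[N-phthaloyl-tert-leucinate], a divalent-rhodium carboxylate, should expel N2 from 13 to give an electrophilic rhodium carbenoid flanked by the ketone and ester carbonyls, which inserts into a C–H bond of the CH2 beta to the ester oxygen through a concerted, asynchronous three-centre (hydride-transfer-like) transition state, forming C3–C4 and releasing the catalyst. The closest known reaction types are the dirhodium-catalysed 1,5 C–H insertion of 3-arylpropyl diazo esters to 4-benzylbutyrolactones and the enantioselective insertions of alpha-diazo beta-keto esters under phthalimido-carboxylate dirhodium catalysts. The lactone closes in the 1,5-insertion mode, through a five-membered cyclic transition state made of the carbenoid carbon, the ester C=O, the ester oxygen, the OCH2 and the reacting CH2. C4 is set by the catalyst, whose four N-phthaloyl-tert-leucinate ligands form a chiral pocket that distinguishes the two enantiotopic homobenzylic hydrogens, whereas C3, lying between two carbonyls, equilibrates through its enol to the trans arrangement. The step needs 1,5 insertion to win over 1,6 insertion at the benzylic CH2, over beta-lactone formation at the deactivated OCH2 and over attack on the electron-rich arene; the ester tether should secure this because only the homobenzylic CH2 is reached through a five-membered transition state and the arene is too remote for a favourable ring size.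

Step 9
Reactants: 14 (3S,4R)-3-(Ar-carbonyl)-4-(Ar-methyl)dihydrofuran-2(3H)-one
Product: 15 (3S,4R)-3-[(S)-Ar(hydroxy)methyl]-4-(Ar-methyl)dihydrofuran-2(3H)-one
Conditions: Zn(BH4)2 (from ZnCl2/NaBH4), Et2O/CH2Cl2, −20 → 0 °C; aq NH4Cl
Reagents that add atoms: none
Why: In this chelation-controlled zinc borohydride reduction of a beta-keto ester, zinc bridges the ketone and lactone carbonyl oxygens, so hydride should arrive on the ketone face next to C3–H and away from ring carbon C4, giving the syn (S) carbinol, while the cold, non-basic medium leaves C3, C4 and the lactone untouched.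

Step 10
Reactants: 15 (3S,4R)-3-[(S)-Ar(hydroxy)methyl]-4-(Ar-methyl)dihydrofuran-2(3H)-one
Product: 16 (3S,4R)-3-[(S)-Ar(tert-butyldimethylsilyloxy)methyl]-4-(Ar-methyl)dihydrofuran-2(3H)-one
Conditions: TBSOTf, 2,6-lutidine, CH2Cl2, −78 → 0 °C
Reagents that add atoms: tert-butyldimethylsilyl trifluoromethanesulfonate (TBSOTf), CC(C)(C)[Si](C)(C)OS(=O)(=O)C(F)(F)F
Why: Silylation of the hindered secondary benzylic alcohol with the silyl triflate and 2,6-lutidine should be fast at low temperature and masks the one hydroxyl that could compete in the later ether closure; no stereocentre is touched.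

Step 11
Reactants: 16 (3S,4R)-3-[(S)-Ar(tert-butyldimethylsilyloxy)methyl]-4-(Ar-methyl)dihydrofuran-2(3H)-one
Product: 17 (2R,3R)-2-[(S)-Ar(tert-butyldimethylsilyloxy)methyl]-3-(Ar-methyl)butane-1,4-diol
Conditions: LiBH4, THF, MeOH (3 equiv), 0 °C → rt; aq NH4Cl
Reagents that add atoms: none
Why: Lithium borohydride reduction of the lactone to the 1,4-diol should outpace beta-elimination of the silyloxy group and is mild enough for the aryl silyl ethers; the two ring stereocentres become C2 and C3 of the diol unchanged.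

Step 12
Reactants: 17 (2R,3R)-2-[(S)-Ar(tert-butyldimethylsilyloxy)methyl]-3-(Ar-methyl)butane-1,4-diol
Product: 20 (3R,4R)-3-[(S)-Ar(tert-butyldimethylsilyloxy)methyl]-4-(Ar-methyl)tetrahydrofuran, via monotosylate 18 (not isolated), via regioisomeric monotosylate 19 (not isolated)
Conditions: TsCl (1.1 equiv), pyridine, DMAP (cat.), CH2Cl2, 0 °C → 40 °C
Reagents that add atoms: none
Why: Monosulfonylation of either primary hydroxyl followed by intramolecular Williamson etherification (5-exo-tet displacement by the remaining primary hydroxyl) should give the same tetrahydrofuran from both monotosylates, the secondary oxygen being blocked as its silyl ether and the reacting CH2 carbons carrying no stereocentre.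

Step 13
Reactants: 20 (3R,4R)-3-[(S)-Ar(tert-butyldimethylsilyloxy)methyl]-4-(Ar-methyl)tetrahydrofuran
Product: 21 (S)-(4-hydroxy-3,5-dimethoxyphenyl)[(3R,4R)-4-(4-hydroxy-3,5-dimethoxybenzyl)tetrahydrofuran-3-yl]methanol (target)
Conditions: TBAF (4 equiv), AcOH (4 equiv), THF, 0 °C → rt, under N2
Reagents that add atoms: none
Why: Fluoride-mediated cleavage of the two aryl silyl ethers and the secondary silyl ether, buffered with acetic acid so that neither phenoxide-driven quinone methide formation nor acid ionisation of the benzylic carbinol can erode the S centre, should release the target.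

**Compound list**

1 | sinapic acid | COc1cc(/C=C/C(=O)O)cc(OC)c1O | starting material
2 | 3-(4-hydroxy-3,5-dimethoxyphenyl)propanoic acid | COc1cc(CCC(=O)O)cc(OC)c1O | intermediate
3 | tert-butyldimethylsilyl 3-Ar-propanoate (silyl ester) | COc1cc(CCC(=O)O[Si](C)(C)C(C)(C)C)cc(OC)c1O[Si](C)(C)C(C)(C)C | intermediate
4 | 3-Ar-propanoic acid | COc1cc(CCC(=O)O)cc(OC)c1O[Si](C)(C)C(C)(C)C | intermediate
5 | 3-Ar-propan-1-ol | COc1cc(CCCO)cc(OC)c1O[Si](C)(C)C(C)(C)C | intermediate
6 | syringic acid | COc1cc(C(=O)O)cc(OC)c1O | starting material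
7 | tert-butyldimethylsilyl 4-(tert-butyldimethylsilyloxy)-3,5-dimethoxybenzoate (silyl ester) | COc1cc(C(=O)O[Si](C)(C)C(C)(C)C)cc(OC)c1O[Si](C)(C)C(C)(C)C | intermediate
8 | 4-(tert-butyldimethylsilyloxy)-3,5-dimethoxybenzoic acid | COc1cc(C(=O)O)cc(OC)c1O[Si](C)(C)C(C)(C)C | intermediate
9 | Meldrum's acid | CC1(C)OC(=O)CC(=O)O1 | starting material
10 | 5-[Ar(hydroxy)methylidene]-2,2-dimethyl-1,3-dioxane-4,6-dione | COc1cc(C(O)=C2C(=O)OC(C)(C)OC2=O)cc(OC)c1O[Si](C)(C)C(C)(C)C | intermediate
11 | aroylketene, 3-Ar-3-oxoprop-1-en-1-one | COc1cc(C(=O)C=C=O)cc(OC)c1O[Si](C)(C)C(C)(C)C | intermediate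
12 | 3-Ar-propyl 3-Ar-3-oxopropanoate | COc1cc(CCCOC(=O)CC(=O)c2cc(OC)c(O[Si](C)(C)C(C)(C)C)c(OC)c2)cc(OC)c1O[Si](C)(C)C(C)(C)C | intermediate
13 | 3-Ar-propyl 2-diazo-3-Ar-3-oxopropanoate | COc1cc(CCCOC(=O)C(=[N+]=[N-])C(=O)c2cc(OC)c(O[Si](C)(C)C(C)(C)C)c(OC)c2)cc(OC)c1O[Si](C)(C)C(C)(C)C | intermediate
14 | (3S,4R)-3-(Ar-carbonyl)-4-(Ar-methyl)dihydrofuran-2(3H)-one | COc1cc(C[C@H]2COC(=O)[C@@H]2C(=O)c2cc(OC)c(O[Si](C)(C)C(C)(C)C)c(OC)c2)cc(OC)c1O[Si](C)(C)C(C)(C)C | intermediate
15 | (3S,4R)-3-[(S)-Ar(hydroxy)methyl]-4-(Ar-methyl)dihydrofuran-2(3H)-one | COc1cc(C[C@H]2COC(=O)[C@@H]2[C@H](O)c2cc(OC)c(O[Si](C)(C)C(C)(C)C)c(OC)c2)cc(OC)c1O[Si](C)(C)C(C)(C)C | intermediate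
16 | (3S,4R)-3-[(S)-Ar(tert-butyldimethylsilyloxy)methyl]-4-(Ar-methyl)dihydrofuran-2(3H)-one | COc1cc(C[C@H]2COC(=O)[C@@H]2[C@H](O[Si](C)(C)C(C)(C)C)c2cc(OC)c(O[Si](C)(C)C(C)(C)C)c(OC)c2)cc(OC)c1O[Si](C)(C)C(C)(C)C | intermediate
17 | (2R,3R)-2-[(S)-Ar(tert-butyldimethylsilyloxy)methyl]-3-(Ar-methyl)butane-1,4-diol | COc1cc(C[C@@H](CO)[C@H](CO)[C@H](O[Si](C)(C)C(C)(C)C)c2cc(OC)c(O[Si](C)(C)C(C)(C)C)c(OC)c2)cc(OC)c1O[Si](C)(C)C(C)(C)C | intermediate
18 | 4-O-tosyl derivative of diol 17 (tosyloxy on the CH2 of the benzyl-bearing carbon) | COc1cc(C[C@@H](COS(=O)(=O)c3ccc(C)cc3)[C@H](CO)[C@H](O[Si](C)(C)C(C)(C)C)c2cc(OC)c(O[Si](C)(C)C(C)(C)C)c(OC)c2)cc(OC)c1O[Si](C)(C)C(C)(C)C | intermediate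
19 | 1-O-tosyl derivative of diol 17 (tosyloxy on the CH2 of the carbon bearing the silyloxybenzyl arm) | COc1cc(C[C@@H](CO)[C@H](COS(=O)(=O)c3ccc(C)cc3)[C@H](O[Si](C)(C)C(C)(C)C)c2cc(OC)c(O[Si](C)(C)C(C)(C)C)c(OC)c2)cc(OC)c1O[Si](C)(C)C(C)(C)C | intermediate
20 | (3R,4R)-3-[(S)-Ar(tert-butyldimethylsilyloxy)methyl]-4-(Ar-methyl)tetrahydrofuran | COc1cc(C[C@H]2COC[C@@H]2[C@H](O[Si](C)(C)C(C)(C)C)c2cc(OC)c(O[Si](C)(C)C(C)(C)C)c(OC)c2)cc(OC)c1O[Si](C)(C)C(C)(C)C | intermediate
21 | (S)-(4-hydroxy-3,5-dimethoxyphenyl)[(3R,4R)-4-(4-hydroxy-3,5-dimethoxybenzyl)tetrahydrofuran-3-yl]methanol | COc1cc(C[C@H]2COC[C@@H]2[C@H](O)c2cc(OC)c(O)c(OC)c2)cc(OC)c1O | target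

**Step count and risks**

Total step count: 13. Longest linear sequence: 11 steps (steps 1–3 and 6–13, from sinapic acid).

Steps most likely to fail:

1. Step 8. The catalyst may discriminate the two enantiotopic homobenzylic hydrogens poorly, or the acceptor/acceptor carbenoid may leak into benzylic 1,6 insertion, beta-lactone formation or carbene dimerisation. The fallback keeps the same C3–C4 insertion but uses an acceptor-only diazoacetate under a carboxamidate catalyst, a combination established for 3-arylpropyl esters, and introduces the aroyl group afterwards. It sets out from alcohol 5 and acid 8 and returns at 14. Alcohol 5 is acylated with bromoacetyl bromide and pyridine to 3-Ar-propyl bromoacetate F1. F1 is converted with N,N'-ditosylhydrazine and DBU in THF into 3-Ar-propyl diazoacetate F2. F2 is cyclised with the divalent-rhodium carboxamidate Rh2(4R-MPPIM)4, dirhodium tetrakis[methyl 1-(3-phenylpropanoyl)-2-oxoimidazolidine-4(R)-carboxylate], in refluxing CH2Cl2 to (R)-4-(Ar-methyl)dihydrofuran-2(3H)-one F3; the enantiomeric catalyst would be taken if the sense proved opposite. Acid 8 is converted with oxalyl chloride and catalytic DMF into 4-(tert-butyldimethylsilyloxy)-3,5-dimethoxybenzoyl chloride F4. The lithium enolate of F3 (LiHMDS, 2.2 equiv, THF, −78 °C) is C-acylated with F4; protonation on work-up should give the thermodynamic trans keto lactone 14.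

2. Step 9. Part of the reduction may run through a non-chelated conformer, in which hydride adds to the opposite ketone face and gives the anti carbinol, or enolisation of the 1,3-dicarbonyl may stall the reduction. The fallback moves stereocontrol from the substrate chelate to a chiral catalyst. It goes from 14 directly to 15 by Noyori–Ikariya asymmetric transfer hydrogenation with the divalent-ruthenium complex RuCl[(S,S)-TsDPEN](p-cymene) in HCO2H/Et3N (5:2) and CH2Cl2 at rt. The catalyst's aryl-ketone recognition should give the S carbinol, as it does for aryl alkyl ketones. C3 is labile in this medium, so it would have to be confirmed that the trans epimer is the one reduced. No new compound is made.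

3. Step 5. The electron-rich, hindered aroyl donor may acylate Meldrum's acid sluggishly, with N-acylurea formation or hydrolysis of the adduct on work-up. The fallback is a magnesium malonate acylation (Masamune–Brooks type). It sets out from 5, 8 and 9 and returns at 12. Alcohol 5 is heated with Meldrum's acid 9 in toluene to 3-oxo-3-(3-Ar-propoxy)propanoic acid F5. Acid 8 is activated with carbonyldiimidazole in THF to 1-[4-(tert-butyldimethylsilyloxy)-3,5-dimethoxybenzoyl]imidazole F6. The magnesium salt of F5 (MgCl2, Et3N, MeCN/THF) is C-acylated by F6 to the 2-aroylmalonic half ester F7, which should decarboxylate on mild acidic work-up to keto ester 12.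

**Further compounds**

F1 | step 8 | 3-Ar-propyl bromoacetate | COc1cc(CCCOC(=O)CBr)cc(OC)c1O[Si](C)(C)C(C)(C)C
F2 | step 8 | 3-Ar-propyl diazoacetate | COc1cc(CCCOC(=O)C=[N+]=[N-])cc(OC)c1O[Si](C)(C)C(C)(C)C
F3 | step 8 | (R)-4-(Ar-methyl)dihydrofuran-2(3H)-one | COc1cc(C[C@H]2COC(=O)C2)cc(OC)c1O[Si](C)(C)C(C)(C)C
F4 | step 8 | 4-(tert-butyldimethylsilyloxy)-3,5-dimethoxybenzoyl chloride | COc1cc(C(=O)Cl)cc(OC)c1O[Si](C)(C)C(C)(C)C
F0 | step 9 | none | none
F5 | step 5 | 3-oxo-3-(3-Ar-propoxy)propanoic acid | COc1cc(CCCOC(=O)CC(=O)O)cc(OC)c1O[Si](C)(C)C(C)(C)C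
F6 | step 5 | 1-[4-(tert-butyldimethylsilyloxy)-3,5-dimethoxybenzoyl]imidazole | COc1cc(C(=O)n2ccnc2)cc(OC)c1O[Si](C)(C)C(C)(C)C
F7 | step 5 | 2-(Ar-carbonyl)-3-oxo-3-(3-Ar-propoxy)propanoic acid | COc1cc(CCCOC(=O)C(C(=O)O)C(=O)c2cc(OC)c(O[Si](C)(C)C(C)(C)C)c(OC)c2)cc(OC)c1O[Si](C)(C)C(C)(C)C
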